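Count the coupling partner first, against the left-handed substrate and the protic impurity that can take it up.

| setting | Sunday's | Saturday's | flask |
|---|---|---|---|
| left-handed substrate | 0.067 M | 0.15 M | 0.10 M |
| right-handed substrate | 0.067 M | 0.15 M | 0.10 M |
| coupling partner | 0.15 M (fed, over 6.0 min) | 0.15 M (fed, over 6.0 min) | 0.150 M (fed, over 6.0 min) |
| protic impurity | 2 mM | 2 mM | 2.00 mM |
| free catalyst | 0.31 mM | 0.31 mM | 0.31 mM |
| stray impurity | 50 µM | 50 µM | 50 µM |
| remark | run made earlier | run made earlier |  |
| time |  |  | 50 min |

| run | time / min | left-handed substrate / % | right-handed substrate / % | left-handed product / % |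
|---|---|---|---|---|
| Sunday's | 4.00 | 37.5 | 48.4 | 12.3 |
| Sunday's | 12.0 | 10.6 | 50.5 | 38.1 |
| Sunday's | 25.0 | 1.3 | 49.3 | 48.2 |
| Sunday's | 40.0 | 1.0 | 48.0 | 49.4 |
| Sunday's | 50.0 | 0.4 | 45.8 | 50.5 |
| Saturday's | 10.0 | 25.3 | 51.0 | 21.2 |
| Saturday's | 20.0 | 11.7 | 49.0 | 35.1 |
| Saturday's | 30.0 | 9.6 | 48.7 | 42.6 |
| Saturday's | 40.0 | 6.8 | 48.1 | 43.2 |
| Saturday's | 50.0 | 6.6 | 47.6 | 43.5 |

(standard deviation of a reading: 1 percentage point)

* part of the left-handed substrate and right-handed substrate charged together that has reacted at 50 min
* excess of left-handed product over right-handed product in the product at 50 min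
* excess of right-handed substrate over left-handed substrate among what is left of the two at 50 min

- free catalyst is single-handed; left-handed substrate and right-handed substrate are mirror images of each other, charged as a racemate, each of them at the stated concentration
- the analysis behind the earlier runs scatters by 1 percentage point, standard deviation
- on the list of suspects stand: coupling partner + protic impurity -> quenched reagent; free catalyst + left-handed substrate <-> catalyst intermediate A; free catalyst + stray impurity -> spent catalyst; coupling partner + catalyst intermediate A -> free catalyst + left-handed product; coupling partner + catalyst intermediate B -> free catalyst + right-handed product; 2 free catalyst <-> resting dimer; free catalyst + right-handed substrate <-> catalyst intermediate B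
- an excess is the difference of the two amounts in percent of their sum
- an excess is below zero if the other one leads

Does the partner outlast the left-handed substrate, the limiting reagent of the wanted coupling? The spare partner, meaning the partner charge less the protic impurity and the left-handed substrate, is 0.0480 M in the flask, so the partner does outlast it. Sunday's run had a spare of 0.0810 M and read 0.4% left-handed substrate at 50.0 min. Saturday's partner fell 2.00 mM short, which is 0.667% of that run's two substrates together, and that run read 6.6% left-handed substrate at 50.0 min, more than the shortfall leaves.

What does a positive spare do? At 50.0 min, Sunday's readings leave 3.30% unaccounted for, each reading scattering by 1 percentage point. Taken as right-handed product, that is 4.42 mM, or 0.0546 per unit of spare.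

How much does the flask make? This reckoning assumes that the leak follows the partner level and lets the spare stand in for its mean over the run. The flask then holds 1.31% right-handed product. With Sunday's left-handed reading as the remainder, this gives a reacted part of 50.9%, a product excess of 94.9% and a substrate excess of 98.4%.

The forecast, resting on the view that “Selectivity comes from the slow right-handed loss in both runs”, differs from this reckoning mainly in the product excess, with 53.4%, 83% and 95%.

The flask gives 51.4%, 93.4% and 98.4%.

    coupling partner + protic impurity → quenched reagent (k = 0.340 M⁻¹ s⁻¹)
    free catalyst + left-handed substrate ⇌ catalyst intermediate A (K = 26.0 M⁻¹, k = 53.0 M⁻¹ s⁻¹)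
    free catalyst + stray impurity → spent catalyst (k = 6200 M⁻¹ s⁻¹)
    coupling partner + catalyst intermediate A → free catalyst + left-handed product (k = 15.0 M⁻¹ s⁻¹)
    coupling partner + catalyst intermediate B → free catalyst + right-handed product (k = 0.220 M⁻¹ s⁻¹)
    2 free catalyst ⇌ resting dimer, settled at all times (K = 1600 M⁻¹)
    free catalyst + right-handed substrate ⇌ catalyst intermediate B (K = 8.70 M⁻¹, k = 17.0 M⁻¹ s⁻¹)

Per intermediate, catalyst intermediate A takes up partner with 15 M⁻¹ s⁻¹ and catalyst intermediate B with 0.22 M⁻¹ s⁻¹, 68.2 times faster, yet at 50.0 min the flask holds 31.5% of its catalyst as B against 0.556% as A. The flask's 0.0453 M of final partner matches the spare less its right-handed product, 0.0446 M. The neighbour flask with 0.26 M of partner has a spare of 0.158 M, for which the leak gives 4.31% right-handed product; it holds 4.64%, at a product excess of 83.0%.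

The runs were generated by integration from invented constants, and the scatter is random.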